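**Plan**
- Oxolane numbering: O1, C2 = ring CH2, C3 = carbinol carbon (OH, 3,4-dimethoxybenzyl), C4 = CH2OH-bearing carbon, C5 = aryl-bearing carbon. The target is (3R,4R,5R), with aryl, CH2OH and the C3 hydroxyl all cis.
- Enabling feature: C2 lies between O1 and the carbinol carbon C3, and O1 sits on C5, 1,3 to C3 (an aldol pattern O1–C5–C4–C3). With C3 raised to a ketone, C2 becomes the diazo carbon of an α-diazoketone five atoms from the C5 hydroxyl, and the same ketone later accepts the benzyl group.
- Retrosynthetic cuts, in order: O-benzyl groups and CH2OH (from vinyl); C3–CH2Ar (ketone plus benzyl-metal); ring bond O1–C2 (carbenoid O–H insertion); C2–C3 (acid plus diazomethane); C4–C5 (syn aldol).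
- Forward: acyclic chain by aldol, one-carbon homologation to the diazoketone, closure of the only ring, benzyl addition (removes the ketone helper), vinyl to CH2OH, debenzylation.
- Stereochemistry: C4 and C5 from the (R)-4-benzyloxazolidinone boron aldol; C3 by addition to the oxolan-3-one anti to the cis vinyl and aryl groups.

Key step: step 5

Remark: the catechol is carried as its bis(benzyl) ether and the CH2OH group as a vinyl group, because an α-vinyl imide gives a reliable syn aldol whereas a β-alkoxy acyl unit risks elimination on enolisation.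

**Step 1**
Reactants: 1 (R)-4-benzyl-1,3-oxazolidin-2-one; 2 (E)-but-2-enoyl chloride
Product: 4 (R)-4-benzyl-3-[(E)-but-2-enoyl]-1,3-oxazolidin-2-one, via N-lithio oxazolidinone 3 (not isolated)
Conditions: n-BuLi, THF, −78 °C; then 2, −78 → 0 °C
Reagents that add atoms: none
Why: N-acylation of the lithiated oxazolidinone by the acid chloride is the standard preparation of Evans imides and should not touch the auxiliary stereocentre.

**Step 2**
Reactants: 4 (R)-4-benzyl-3-[(E)-but-2-enoyl]-1,3-oxazolidin-2-one; 5 3,4-bis(benzyloxy)benzaldehyde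
Product: 8 (4R)-4-benzyl-3-{(2R)-2-[(R)-[3,4-bis(benzyloxy)phenyl](hydroxy)methyl]but-3-enoyl}-1,3-oxazolidin-2-one, via dibutylboron dienolate 6 (not isolated), via boron aldolate 7 (not isolated)
Conditions: Bu2BOTf, Et3N, CH2Cl2, −78 → 0 °C; then 5, −78 → 0 °C; pH 7 buffer, MeOH, H2O2, 0 °C
Reagents that add atoms: none
Why: Evans syn aldol reaction: the (Z)-boron dienolate reacts at its α-carbon through a Zimmerman–Traxler chair with one face blocked by the (R)-benzyl group of the auxiliary, so the future C5 (R carbinol) and C4 (R, vinyl-bearing) should be set together in the syn relationship that becomes cis in the ring.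

**Step 3**
Reactants: 8 aldol adduct
Product: 10 (2R)-2-[(R)-[3,4-bis(benzyloxy)phenyl](hydroxy)methyl]but-3-enoic acid, via peroxy acid 9 (not isolated)
Conditions: LiOH, H2O2, THF/H2O, 0 °C; aq Na2SO3; then cold 1 M HCl to pH 3
Reagents that add atoms: hydrogen peroxide, OO
Why: Hydroperoxide cleavage of the imide attacks the exocyclic carbonyl selectively, releases auxiliary 1 for reuse, and at 0 °C should leave the enolisable α-vinyl centre and the aldol unit intact.

**Step 4**
Reactants: 10 hydroxy acid
Product: 12 (3R,4R)-4-[3,4-bis(benzyloxy)phenyl]-1-diazo-3-ethenyl-4-hydroxybutan-2-one, via mixed isobutyl carbonic anhydride 11 (not isolated)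
Conditions: i-BuOCOCl, N-methylmorpholine, THF, −20 °C; then CH2N2, Et2O, −20 → 0 °C
Reagents that add atoms: diazomethane, C=[N+]=[N-]
Why: Mixed-anhydride activation is selective for the carboxylate over the secondary hydroxyl at −20 °C, and acylation of diazomethane (first stage of the Arndt–Eistert sequence, known on unprotected β-hydroxy amino acids) should add the future ring CH2 as a diazo carbon.

**Step 5**
Reactants: 12 hydroxy diazoketone
Product: 13 (4R,5R)-5-[3,4-bis(benzyloxy)phenyl]-4-ethenyloxolan-3-one
Conditions: Rh2(OAc)4 (1 mol %), CH2Cl2, rt, slow addition of 12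
Reagents that add atoms: none
Why: Rh2(OAc)4 decomposes the diazoketone with loss of N2 to an electrophilic rhodium carbenoid at C1, the C4 hydroxyl oxygen adds to it to give a five-membered oxonium ylide, and a 1,2-proton shift with release of the catalyst delivers the oxolan-3-one, so the O1–C2 ring bond is formed. The closest known reaction type is the Rh2(OAc)4-catalysed intramolecular O–H insertion of 1-diazo-4-hydroxybutan-2-ones to dihydrofuran-3(2H)-ones. The single ring (O1, C2, C3, C4, C5) closes in a five-membered exo mode, the oxygen attacking the trigonal carbenoid carbon whose C=Rh bond stays outside the ring. No new stereocentre arises: C4 and C5 come unchanged from the aldol step, and the neutral, base-free medium should keep the enolisable C4 centre (α to the new ketone, cis to the aryl group) from epimerising. The step needs chemoselectivity for the O–H bond over the vinyl group, the electron-rich arene and a second molecule of substrate; the hydroxyl is the only donor that reaches the carbenoid through a five-membered transition state (the vinyl group could only give a bicyclo[2.1.0]pentanone and the arene a six-membered ring), and slow addition at high dilution suppresses intermolecular insertion.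

**Step 6**
Reactants: 13 oxolan-3-one; 14 4-(chloromethyl)-1,2-dimethoxybenzene
Product: 17 (3R,4R,5R)-5-[3,4-bis(benzyloxy)phenyl]-3-(3,4-dimethoxybenzyl)-4-ethenyloxolan-3-ol, via benzylic Grignard reagent 15 (not isolated), via benzylic organocerium reagent 16 (not isolated)
Conditions: 14, Mg, THF, 0 °C; anhydrous CeCl3, THF, −78 °C; then 13, −78 °C; aq NH4Cl
Reagents that add atoms: none
Why: 1,2-addition of a weakly basic benzylic organocerium reagent to the ketone; the vinyl group at C4 and the aryl group at C5 lie on the same face, so the nucleophile should enter from the opposite face, placing the benzyl group trans and the new hydroxyl cis to them (3R).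

**Step 7**
Reactants: 17 vinyl carbinol
Product: 19 (3R,4R,5R)-5-[3,4-bis(benzyloxy)phenyl]-3-(3,4-dimethoxybenzyl)-4-(hydroxymethyl)oxolan-3-ol, via oxolane-3-carbaldehyde 18 (not isolated)
Conditions: O3, CH2Cl2/MeOH, NaHCO3, −78 °C (stopped at consumption of the alkene); Me2S; then NaBH4, 0 °C
Reagents that add atoms: ozone, [O-][O+]=O
Why: Ozonolysis of the only alkene with reductive work-up, the aldehyde being reduced in the same flask by NaBH4 so that the C4 centre next to the formyl group should have no time to epimerise.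

**Step 8**
Reactants: 19 bis(benzyl) ether diol
Product: 20 (3R,4R,5R)-5-(3,4-dihydroxyphenyl)-3-(3,4-dimethoxybenzyl)-4-(hydroxymethyl)oxolan-3-ol
Conditions: H2 (1 atm), Pd/C, EtOAc/MeOH, rt
Reagents that add atoms: none
Why: Hydrogenolysis of aryl benzyl ethers on Pd/C is much faster than cleavage of the cyclic benzylic C5–O1 bond, so stopping after uptake for two benzyl groups should give the catechol without ring opening.

**Compound list**
1 | (R)-4-benzyl-1,3-oxazolidin-2-one | O=C1N[C@H](Cc2ccccc2)CO1 | starting material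
2 | (E)-but-2-enoyl chloride | C/C=C/C(=O)Cl | starting material
3 | N-lithio-(R)-4-benzyl-1,3-oxazolidin-2-one | [Li]N1C(=O)OC[C@H]1Cc1ccccc1 | intermediate (not isolated)
4 | (R)-4-benzyl-3-[(E)-but-2-enoyl]-1,3-oxazolidin-2-one | C/C=C/C(=O)N1C(=O)OC[C@H]1Cc1ccccc1 | intermediate
5 | 3,4-bis(benzyloxy)benzaldehyde | O=Cc1ccc(OCc2ccccc2)c(OCc2ccccc2)c1 | starting material
6 | (R)-4-benzyl-3-[(1Z)-1-(dibutylboranyloxy)buta-1,3-dien-1-yl]-1,3-oxazolidin-2-one | C=C/C=C(\OB(CCCC)CCCC)N1C(=O)OC[C@H]1Cc1ccccc1 | intermediate (not isolated)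
7 | O-dibutylboranyl aldolate of 8 | CCCCB(CCCC)O[C@@H](c1ccc(OCc2ccccc2)c(OCc2ccccc2)c1)[C@H](C(=O)N1C(=O)OC[C@H]1Cc1ccccc1)C=C | intermediate (not isolated)
8 | (4R)-4-benzyl-3-{(2R)-2-[(R)-[3,4-bis(benzyloxy)phenyl](hydroxy)methyl]but-3-enoyl}-1,3-oxazolidin-2-one | O[C@@H](c1ccc(OCc2ccccc2)c(OCc2ccccc2)c1)[C@H](C(=O)N1C(=O)OC[C@H]1Cc1ccccc1)C=C | intermediate
9 | (2R)-2-[(R)-[3,4-bis(benzyloxy)phenyl](hydroxy)methyl]but-3-eneperoxoic acid | O[C@@H](c1ccc(OCc2ccccc2)c(OCc2ccccc2)c1)[C@H](C(=O)OO)C=C | intermediate (not isolated)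
10 | (2R)-2-[(R)-[3,4-bis(benzyloxy)phenyl](hydroxy)methyl]but-3-enoic acid | O[C@@H](c1ccc(OCc2ccccc2)c(OCc2ccccc2)c1)[C@H](C(=O)O)C=C | intermediate
11 | mixed isobutyl carbonic anhydride of 10 | O[C@@H](c1ccc(OCc2ccccc2)c(OCc2ccccc2)c1)[C@H](C(=O)OC(=O)OCC(C)C)C=C | intermediate (not isolated)
12 | (3R,4R)-4-[3,4-bis(benzyloxy)phenyl]-1-diazo-3-ethenyl-4-hydroxybutan-2-one | O[C@@H](c1ccc(OCc2ccccc2)c(OCc2ccccc2)c1)[C@H](C(=O)C=[N+]=[N-])C=C | intermediate
13 | (4R,5R)-5-[3,4-bis(benzyloxy)phenyl]-4-ethenyloxolan-3-one | O=C1CO[C@@H](c2ccc(OCc3ccccc3)c(OCc3ccccc3)c2)[C@H]1C=C | intermediate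
14 | 4-(chloromethyl)-1,2-dimethoxybenzene | COc1ccc(CCl)cc1OC | starting material
15 | (3,4-dimethoxybenzyl)magnesium chloride | COc1ccc(C[Mg]Cl)cc1OC | intermediate (not isolated)
16 | dichloro(3,4-dimethoxybenzyl)cerium | COc1ccc(C[Ce](Cl)Cl)cc1OC | intermediate (not isolated)
17 | (3R,4R,5R)-5-[3,4-bis(benzyloxy)phenyl]-3-(3,4-dimethoxybenzyl)-4-ethenyloxolan-3-ol | COc1ccc(C[C@]2(O)CO[C@@H](c3ccc(OCc4ccccc4)c(OCc4ccccc4)c3)[C@H]2C=C)cc1OC | intermediate
18 | (2R,3R,4R)-2-[3,4-bis(benzyloxy)phenyl]-4-(3,4-dimethoxybenzyl)-4-hydroxyoxolane-3-carbaldehyde | COc1ccc(C[C@]2(O)CO[C@@H](c3ccc(OCc4ccccc4)c(OCc4ccccc4)c3)[C@H]2C=O)cc1OC | intermediate (not isolated)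
19 | (3R,4R,5R)-5-[3,4-bis(benzyloxy)phenyl]-3-(3,4-dimethoxybenzyl)-4-(hydroxymethyl)oxolan-3-ol | COc1ccc(C[C@]2(O)CO[C@@H](c3ccc(OCc4ccccc4)c(OCc4ccccc4)c3)[C@H]2CO)cc1OC | intermediate
20 | (3R,4R,5R)-5-(3,4-dihydroxyphenyl)-3-(3,4-dimethoxybenzyl)-4-(hydroxymethyl)oxolan-3-ol | COc1ccc(C[C@]2(O)CO[C@@H](c3ccc(O)c(O)c3)[C@H]2CO)cc1OC | target

**Step count:** 8 steps in total; longest linear sequence 8 steps (1 → 4 → 8 → 10 → 12 → 13 → 17 → 19 → 20).

**Steps most likely to fail**

Step 4. The free benzylic hydroxyl may compete for the chloroformate or close onto the activated carboxyl (β-lactonisation), and the vinyl double bond may migrate into conjugation under base. The fallback sets out from aldol adduct 8 and avoids diazo chemistry altogether. Transamidation with MeNHOMe·HCl and AlMe3 in CH2Cl2 should give the Weinreb amide F1 with release of the auxiliary. Chloromethyllithium (ICH2Cl, MeLi·LiBr, THF, −78 °C, the hydroxyl carried as its lithium alkoxide) should convert it into the chloromethyl ketone F2. Ag2O in CH2Cl2 should then close the O1–C2 bond by intramolecular O-alkylation at the activated α-carbon, coming back to the route at ketone 13.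

Step 6. The β,γ-unsaturated ketone may enolise (epimerisation at C4, alkene migration, β-elimination of the ring oxygen), the electron-rich benzylic halide may undergo Wurtz coupling during Grignard formation, or facial selectivity may be insufficient. The fallback sets out from ketone 13 and makes the aryl–CH2 bond last. Chloromethyllithium (ICH2Cl, MeLi·LiBr, THF, −78 °C), a small and weakly basic carbenoid, should add from the face opposite the vinyl and aryl groups to give the chlorohydrin F3. Its lithium alkoxide should close on warming to the spiro-epoxide F4 (oxirane oxygen cis to the vinyl group). 3,4-Dimethoxyphenylmagnesium bromide with catalytic CuI in THF should open the oxirane at its CH2 carbon, coming back to the route at carbinol 17.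

Step 7. Ozone may over-oxidise the dialkoxyarenes, and the β-hydroxy aldehyde may epimerise or undergo retro-aldol cleavage before reduction. The fallback sets out from carbinol 17. Dihydroxylation of the vinyl group with catalytic OsO4 and N-methylmorpholine N-oxide (acetone/H2O) should give the triol F5 as a mixture of epimers at the new carbinol carbon. NaIO4 cleavage of the 1,2-diol should give aldehyde 18 with loss of formaldehyde, and NaBH4 reduction comes back to the route at diol 19.

**Further compounds**
F1 | step 4 | (2R)-2-[(R)-[3,4-bis(benzyloxy)phenyl](hydroxy)methyl]-N-methoxy-N-methylbut-3-enamide | O[C@@H](c1ccc(OCc2ccccc2)c(OCc2ccccc2)c1)[C@H](C(=O)N(C)OC)C=C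
F2 | step 4 | (3R,4R)-4-[3,4-bis(benzyloxy)phenyl]-1-chloro-3-ethenyl-4-hydroxybutan-2-one | O[C@@H](c1ccc(OCc2ccccc2)c(OCc2ccccc2)c1)[C@H](C(=O)CCl)C=C
F3 | step 6 | (3R,4R,5R)-5-[3,4-bis(benzyloxy)phenyl]-3-(chloromethyl)-4-ethenyloxolan-3-ol | ClC[C@]1(O)CO[C@@H](c2ccc(OCc3ccccc3)c(OCc3ccccc3)c2)[C@H]1C=C
F4 | step 6 | (3S,6R,7R)-6-[3,4-bis(benzyloxy)phenyl]-7-ethenyl-1,5-dioxaspiro[2.4]heptane | C1[C@]2(O1)CO[C@@H](c3ccc(OCc4ccccc4)c(OCc4ccccc4)c3)[C@H]2C=C
F5 | step 7 | (3R,4R,5R)-5-[3,4-bis(benzyloxy)phenyl]-4-(1,2-dihydroxyethyl)-3-(3,4-dimethoxybenzyl)oxolan-3-ol, mixture of side-chain epimers | COc1ccc(C[C@]2(O)CO[C@@H](c3ccc(OCc4ccccc4)c(OCc4ccccc4)c3)[C@H]2C(O)CO)cc1OC
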